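**Retrosynthetic overview**
1. Target 21 ⇐ macrocycle 19 by a one-flask double transannular cation–olefin cyclisation: epoxide opening forms C4–C16, then the C7 allyl cation forms C7–C16, with the isopropenyl CH2 acting twice as nucleophile.
2. 19 ⇐ 17 by ring-closing enyne metathesis, which makes the 14-membered ring, the 9E alkene and the C8 exo-methylene at once.
3. 17 ⇐ 16 by hydroxyl-directed epoxidation; 16 ⇐ 8 + 14 by chromium-mediated allylation (C1–C2 bond, C2 carbinol, isopropenyl group).
4. 8 ⇐ (R)-citronellal (C12 from the chiral pool, C14–O by proline aminoxylation); 14 ⇐ geranyl acetate.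
5. Ring order: 14-membered carbocycle → six-membered ring → five-membered ring.

Assumption: atoms are numbered as in the cembrane/trinervitane skeleton (C1–C14 ring, C15–C17 isopropenyl unit, C18 on C4, C19 on C8, C20 on C12). C7 and the C1 carbinol/bromide are carried as epimer mixtures because both centres are erased later.

**Step 1**
Reactants: 1 (R)-citronellal
Product: 2 (4R)-4,8-dimethylnona-1,7-diene
Conditions: Ph3PCH3Br, KOtBu, THF, 0 °C to rt
Reagents that add atoms: methyltriphenylphosphonium bromide (C[P+](c1ccccc1)(c1ccccc1)c1ccccc1.[Br-])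
Why: Wittig methylenation of the aldehyde; the stereocentre (future C12, from the chiral pool) is β to the carbonyl and is not touched.

**Step 2**
Reactants: 2 (4R)-4,8-dimethylnona-1,7-diene
Product: 3 (4R)-4-methylhept-6-enal
Conditions: O3 (1.0 equiv, Sudan Red 7B end point), CH2Cl2, pyridine, −78 °C; then Me2S
Reagents that add atoms: ozone (O=[O+][O-])
Why: Chemoselective ozonolysis, the trisubstituted alkene being far more reactive toward ozone than the terminal one, gives the aldehyde whose carbonyl carbon is the future C1 and whose α-CH2 is the future C14.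

**Step 3**
Reactants: 3 (4R)-4-methylhept-6-enal
Product: 6 (4S,6S)-2,6-dimethylnona-1,8-diene-3,4-diol (C3 epimers), via aminoxy aldehyde 4 (not isolated), via aminoxy alcohol 5 (not isolated)
Conditions: D-proline (20 mol %), PhNO, CHCl3, 4 °C; evaporate cold, THF, CH2=C(CH3)MgBr (3.5 equiv), −78 °C; then AcOH, Zn, rt
Reagents that add atoms: nitrosobenzene (O=Nc1ccccc1); isopropenylmagnesium bromide (C=C(C)[Mg]Br)
Why: Proline-catalysed enamine α-aminoxylation sets the C–O centre (D-proline gives 2S, the future 14S), Grignard addition puts C15–C17 on C1 (its carbinol configuration is irrelevant because this carbon becomes the allylmetal terminus in step 9) and Zn/AcOH reduces the N–O bond.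

**Step 4**
Reactants: 6 (4S,6S)-2,6-dimethylnona-1,8-diene-3,4-diol
Product: 8 (4S,6S)-3-bromo-2,6-dimethylnona-1,8-dien-4-yl acetate (C3 epimers), via cyclic orthoacetate 7 (not isolated)
Conditions: MeC(OMe)3, PPTS (cat.), CH2Cl2, rt; then AcBr, 0 °C
Reagents that add atoms: trimethyl orthoacetate (COC(C)(OC)OC); acetyl bromide (CC(=O)Br)
Why: Kolb–Sharpless conversion of a diol into an acetoxy bromide, in which bromide opens the 1,3-dioxolan-2-ylium ion at the allylic carbon so that the acetate ends on C14 with retention because the C14–O bond is never broken.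

**Step 5**
Reactants: 9 geranyl acetate
Product: 10 (2E)-3-methyl-6-oxohex-2-en-1-yl acetate
Conditions: O3 (1.0 equiv, Sudan Red 7B end point), CH2Cl2, pyridine, −78 °C; then Me2S
Reagents that add atoms: ozone (O=[O+][O-])
Why: Chemoselective ozonolysis of the distal trisubstituted alkene, the 2,3-alkene being deactivated by its allylic acetate, leaves the E geometry of the future C3=C4 untouched.

**Step 6**
Reactants: 10 (2E)-3-methyl-6-oxohex-2-en-1-yl acetate
Product: 12 (2E)-6-[(tert-butoxycarbonyl)oxy]-3-methyloct-2-en-7-yn-1-yl acetate (racemic), via bromomagnesium alkoxide 11 (not isolated)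
Conditions: HC≡CMgBr (1.1 equiv), THF, −78 °C; then Boc2O, DMAP (cat.), −78 to 0 °C
Reagents that add atoms: ethynylmagnesium bromide (C#C[Mg]Br); di-tert-butyl dicarbonate (CC(C)(C)OC(=O)OC(=O)OC(C)(C)C)
Why: 1,2-Addition of the acetylide to the aldehyde (much faster than attack on the acetate at −78 °C) and in-flask O-acylation give the C7 carbonate that masks the hydroxyl and later serves as leaving group; C7 is deliberately racemic because it becomes an allyl cation in step 12.

**Step 7**
Reactants: 12 (2E)-6-[(tert-butoxycarbonyl)oxy]-3-methyloct-2-en-7-yn-1-yl acetate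
Product: 13 tert-butyl (6E)-8-hydroxy-6-methyloct-6-en-1-yn-3-yl carbonate
Conditions: K2CO3 (0.2 equiv), MeOH, 0 °C
Reagents that add atoms: none
Why: Base-catalysed transesterification removes the primary acetate while the hindered secondary tert-butyl carbonate survives at 0 °C.

**Step 8**
Reactants: 13 tert-butyl (6E)-8-hydroxy-6-methyloct-6-en-1-yn-3-yl carbonate
Product: 14 (2E)-6-[(tert-butoxycarbonyl)oxy]-3-methyloct-2-en-7-ynal
Conditions: MnO2, CH2Cl2, rt
Reagents that add atoms: none
Why: MnO2 allylic oxidation gives the E-enal without touching the alkyne or the carbonate.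

**Step 9**
Reactants: 8 (4S,6S)-3-bromo-2,6-dimethylnona-1,8-dien-4-yl acetate; 14 (2E)-6-[(tert-butoxycarbonyl)oxy]-3-methyloct-2-en-7-ynal
Product: 16 open-chain allylation product (1R,2S,3E,12S,14S; C7 epimers), via allylchromium dichloride 15 (not isolated)
Conditions: CrCl2 (4 equiv), THF, 0 °C to rt
Reagents that add atoms: none
Why: Nozaki–Hiyama allylation, in which the allylchromium adds 1,2 to the enal through its γ-carbon in a chair transition state (C1–C2 bond, isopropenyl group, 1,2-anti) and the C14 centre directs the face (C14–H eclipsing the C15 methyl to relieve A(1,3) strain, aldehyde entering anti to the C13 chain), which predicts the 2S carbinol drawn.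

**Step 10**
Reactants: 16 open-chain allylation product
Product: 17 (3S,4S)-epoxide of 16 (1R,2R,3S,4S,12S,14S; C7 epimers)
Conditions: VO(acac)2 (5 mol %), t-BuOOH (1.3 equiv), CH2Cl2, 0 °C
Reagents that add atoms: tert-butyl hydroperoxide (CC(C)(C)OO)
Why: Hydroxyl-directed vanadium-catalysed epoxidation touches only the allylic C3=C4 alkene and, because of A(1,3) strain between the C2 substituents and the cis C18 methyl, gives the threo (3S,4S) epoxy alcohol.

**Step 11**
Reactants: 17 (3S,4S)-epoxide of 16
Product: 19 (1R,2R,3S,4S,9E,12S,14S)-14-acetoxy-7-[(tert-butoxycarbonyl)oxy]-3,4-epoxycembra-8(19),9,15-trien-2-ol (C7 epimers), via butadiene 18 (not isolated)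
Conditions: RuCl2(PCy3)2(=CHPh) (first-generation Grubbs catalyst, 15 mol %), C2H4 (1 atm), CH2Cl2 (1 mM), 40 °C
Reagents that add atoms: ethylene (C=C)
Why: Ring-closing enyne metathesis under ethylene (alkyne to 2-substituted butadiene, then ring closure onto the terminal alkene with loss of ethylene) forms the 14-membered ring, the 9E alkene and the C8 exo-methylene at once, and the first-generation catalyst leaves the hindered 1,1-disubstituted isopropenyl group alone.

**Step 12**
Reactants: 19 (1R,2R,3S,4S,9E,12S,14S)-14-acetoxy-7-[(tert-butoxycarbonyl)oxy]-3,4-epoxycembra-8(19),9,15-trien-2-ol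
Product: 21 (2R,3R,4S,7R,9E,12S,14S,16S)-14-acetoxytrinervita-1(15),8(19),9-triene-2,3-diol (the target), via bicyclic carbonate 20 (not isolated)
Conditions: BF3·OEt2 (2.5 equiv), CH2Cl2 (5 mM), −78 to −30 °C; then aq NaHCO3
Reagents that add atoms: none
Why: Proposed new method: BF3 opens the epoxide at tertiary C4, the isopropenyl CH2 (C16) attacks anti to the departing oxygen through a chair (C4 inverted, 3-OH cis to C18), the C15 cation loses a C16 proton to give the 15(16)-ene 20, the C7 carbonate then ionises to an allyl cation that the same carbon C16 attacks in a 5-exo closure (cis ring fusion enforced by the C4–C5–C6 tether, C8 placed by the eleven-membered tether, both C7 epimers converge) and loss of H1 gives the 1(15)-alkene with C8=C19 restored; the closest known reaction types are the Lewis-acid epoxide-initiated transannular cyclisation of epoxycembrenes to secotrinervitanes and the Johnson allyl-cation-initiated olefin cyclisation, merged here so that one isopropenyl group serves twice as nucleophile.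

**Compound list**
1 | (R)-citronellal, (3R)-3,7-dimethyloct-6-enal | O=CC[C@H](C)CCC=C(C)C | starting material
2 | (4R)-4,8-dimethylnona-1,7-diene | C=CC[C@H](C)CCC=C(C)C | intermediate
3 | (4R)-4-methylhept-6-enal | C=CC[C@H](C)CCC=O | intermediate
4 | (2S,4S)-4-methyl-2-[(phenylamino)oxy]hept-6-enal | C=CC[C@H](C)C[C@H](ONc1ccccc1)C=O | intermediate
5 | (4S,6S)-2,6-dimethyl-4-[(phenylamino)oxy]nona-1,8-dien-3-ol, C3 epimers | C=CC[C@H](C)C[C@H](ONc1ccccc1)C(O)C(C)=C | intermediate
6 | (4S,6S)-2,6-dimethylnona-1,8-diene-3,4-diol, C3 epimers | C=CC[C@H](C)C[C@H](O)C(O)C(C)=C | intermediate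
7 | cyclic orthoacetate of 6: (5S)-2-methoxy-2-methyl-5-[(2S)-2-methylpent-4-en-1-yl]-4-(prop-1-en-2-yl)-1,3-dioxolane | C=CC[C@H](C)C[C@@H]1OC(C)(OC)OC1C(C)=C | intermediate
8 | (4S,6S)-3-bromo-2,6-dimethylnona-1,8-dien-4-yl acetate, C3 epimers | C=CC[C@H](C)C[C@H](OC(C)=O)C(Br)C(C)=C | intermediate
9 | geranyl acetate, (2E)-3,7-dimethylocta-2,6-dien-1-yl acetate | CC(C)=CCC/C(C)=C/COC(C)=O | starting material
10 | (2E)-3-methyl-6-oxohex-2-en-1-yl acetate | O=CCC/C(C)=C/COC(C)=O | intermediate
11 | bromomagnesium alkoxide of (2E)-6-hydroxy-3-methyloct-2-en-7-yn-1-yl acetate, racemic | C#CC(O[Mg]Br)CC/C(C)=C/COC(C)=O | intermediate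
12 | (2E)-6-[(tert-butoxycarbonyl)oxy]-3-methyloct-2-en-7-yn-1-yl acetate, racemic | C#CC(OC(=O)OC(C)(C)C)CC/C(C)=C/COC(C)=O | intermediate
13 | tert-butyl (6E)-8-hydroxy-6-methyloct-6-en-1-yn-3-yl carbonate, racemic | C#CC(OC(=O)OC(C)(C)C)CC/C(C)=C/CO | intermediate
14 | (2E)-6-[(tert-butoxycarbonyl)oxy]-3-methyloct-2-en-7-ynal, racemic | C#CC(OC(=O)OC(C)(C)C)CC/C(C)=C/C=O | intermediate
15 | dichloro[(2E,4S,6S)-4-acetoxy-2,6-dimethylnona-2,8-dien-1-yl]chromium (trivalent chromium) | C=CC[C@H](C)C[C@H](OC(C)=O)/C=C(\C)C[Cr](Cl)Cl | intermediate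
16 | open-chain allylation product HC≡C–C7H(OBoc)–C6H2–C5H2–C4(Me)=C3H–C2H(OH)–C1H(isopropenyl)–C14H(OAc)–C13H2–C12H(Me)–C11H2–C10H=CH2; 1R,2S,3E,12S,14S, C7 epimers | C=CC[C@H](C)C[C@H](OC(C)=O)[C@H](C(C)=C)[C@@H](O)/C=C(\C)CCC(OC(=O)OC(C)(C)C)C#C | intermediate
17 | (3S,4S)-3,4-epoxide of 16; 1R,2R,3S,4S,12S,14S, C7 epimers | C=CC[C@H](C)C[C@H](OC(C)=O)[C@H](C(C)=C)[C@@H](O)[C@@H]1O[C@@]1(C)CCC(OC(=O)OC(C)(C)C)C#C | intermediate
18 | butadiene from 17 (C≡CH converted into CH2=C8–C9H=CH2), otherwise as 17 | C=CC[C@H](C)C[C@H](OC(C)=O)[C@H](C(C)=C)[C@@H](O)[C@@H]1O[C@@]1(C)CCC(OC(=O)OC(C)(C)C)C(=C)C=C | intermediate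
19 | (1R,2R,3S,4S,9E,12S,14S)-14-acetoxy-7-[(tert-butoxycarbonyl)oxy]-3,4-epoxycembra-8(19),9,15-trien-2-ol, C7 epimers | C=C1/C=C/C[C@H](C)C[C@H](OC(C)=O)[C@H](C(C)=C)[C@@H](O)[C@@H]2O[C@@]2(C)CCC1OC(=O)OC(C)(C)C | intermediate
20 | (1R,2R,3R,4S,9E,12S,14S)-14-acetoxy-7-[(tert-butoxycarbonyl)oxy]-7,16-secotrinervita-8(19),9,15-triene-2,3-diol, C7 epimers | C=C1/C=C/C[C@H](C)C[C@H](OC(C)=O)[C@@H]2C(C)=C[C@](C)(CCC1OC(=O)OC(C)(C)C)[C@@H](O)[C@@H]2O | intermediate
21 | (2R,3R,4S,7R,9E,12S,14S,16S)-14-acetoxytrinervita-1(15),8(19),9-triene-2,3-diol, CNP0291538.1 | C=C1/C=C/C[C@H](C)C[C@H](OC(C)=O)C2=C(C)[C@@H]3[C@H]1CC[C@]3(C)[C@@H](O)[C@@H]2O | target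

**Step count**
Total steps: 12. Longest linear sequence: 8 (steps 1–4 then 9–12; the western branch, steps 5–8 then 9–12, is equally long).

**Three steps most likely to fail, with fallbacks**

Step 12 (double cyclisation) is the least certain. The C4 cation may instead be captured by the diene CH2 (C19) or by O3 as a bridged ether, the C15 cation may lose H1 or H17 to give alkenes that cannot close, and the allylic acetate of the product may ionise. The fallback sets out from 19 and returns at 21. Only the epoxide cyclisation is run (BF3·OEt2, 2,6-di-tert-butylpyridine, CH2Cl2, −78 °C) and bicyclic carbonate 20 is isolated. The five-membered ring is then closed by an Oppolzer-type palladium-ene reaction (Pd(PPh3)4, AcOH, 75 °C): the π-allyl palladium from the C7 carbonate inserts the C15=C16 alkene and β-hydride elimination gives the 15(17)-exo-methylene isomer F1. RhCl3·3H2O (cat.) in EtOH then moves that alkene into the tetrasubstituted 1(15) position to give 21.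

Step 11 (macrocyclic enyne metathesis) may give E/Z mixtures at C9=C10, oligomers, or ring closure of the terminal alkene onto the isopropenyl group. The fallback sets out from 8 and 14 and returns at 19; it makes the C9=C10 bond first and closes the macrocycle at C1–C2. Alkyne 14 is converted with C2H4 and RuCl2(PCy3)2(=CHPh) into its 2-substituted butadiene and cross-metathesised in the same flask with bromide 8 (second-generation Hoveyda–Grubbs catalyst RuCl2(H2IMes)(=CH–C6H4-2-OiPr), CH2Cl2, rt) to give open-chain bromo dienal F2. CrCl2 in THF at 2 mM closes the 14-membered ring by intramolecular allylation to macrocyclic dienol F3. VO(acac)2/t-BuOOH epoxidation of F3 gives 19.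

Step 9 (chromium allylation) depends on substrate control for the C2 configuration, which fixes the epoxide face and hence the absolute sense of both new rings. The allylchromium 15 may also lose acetate by 1,4-elimination to a diene. The fallback sets out from 8 and returns at 16. CuCl/Xantphos/KOtBu with B2pin2 converts 8 by SN2' borylation into (E)-allylboronate F4. Allylboration of 14 catalysed by the chiral phosphoric acid (R)-TRIP (5 mol %, toluene, −30 °C) then gives 16 with C2 set by the catalyst and C1 anti through the chair transition state, without an organometallic that can eliminate acetate.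

**Further compounds**
F1 | step 12 | (1R,2R,3R,4S,7R,9E,12S,14S,16S)-14-acetoxytrinervita-8(19),9,15(17)-triene-2,3-diol | C=C1/C=C/C[C@H](C)C[C@H](OC(C)=O)[C@@H]2C(=C)[C@@H]3[C@H]1CC[C@]3(C)[C@@H](O)[C@@H]2O
F2 | step 11 | open-chain bromo dienal OHC–C3H=C4(Me)–C5H2–C6H2–C7H(OBoc)–C8(=CH2)–C9H=C10H–C11H2–C12H(Me)–C13H2–C14H(OAc)–C1H(Br)–C(Me)=CH2; 3E,9E,12S,14S | O=C/C=C(\C)CCC(OC(=O)OC(C)(C)C)C(=C)/C=C/C[C@H](C)C[C@H](OC(C)=O)C(Br)C(C)=C
F3 | step 11 | (1R,2S,3E,9E,12S,14S)-14-acetoxy-7-[(tert-butoxycarbonyl)oxy]cembra-3,8(19),9,15-tetraen-2-ol | C=C1/C=C/C[C@H](C)C[C@H](OC(C)=O)[C@H](C(C)=C)[C@@H](O)/C=C(\C)CCC1OC(=O)OC(C)(C)C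
F4 | step 9 | 2-[(2E,4S,6S)-4-acetoxy-2,6-dimethylnona-2,8-dien-1-yl]-4,4,5,5-tetramethyl-1,3,2-dioxaborolane | C=CC[C@H](C)C[C@H](OC(C)=O)/C=C(\C)CB1OC(C)(C)C(C)(C)O1
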